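The route rests on breaking the C4–C5 bond of the six-membered carbocycle. The adjacent hydroxyls on C4 (secondary) and C5 (tertiary) are read as an acyloin after reduction, and C5 plus the heptadecenyl chain is simply the oleoyl group, C5 being the former carboxyl carbon. A chiral triazolylidene turns the C4 aldehyde of an open-chain keto aldehyde into an acyl anion equivalent that attacks the C5 ketone, so one operation closes the ring and sets C5. The precursor is an oleoyl ketone whose C6 methylene carries a C1 dithiane and, on it, a 3-oxopropyl arm (C2–C4). The resulting C4 ketone, enolisable only toward C3, then introduces C2=C3 before its reduction.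

Key step: step 6

Remark: ring atoms are numbered as in the target (C1 carbonyl, C2=C3, C4 carbinol, C5 tertiary carbinol, C6 methylene); the (5aS,10bR) antipode of the triazolium salt is assumed to give the (S) ketol, and its equally available mirror image is used should the facial sense prove opposite.

Step 1
Reactants: 1 oleic acid [(Z)-octadec-9-enoic acid]
Product: 2 (Z)-N-methoxy-N-methyloctadec-9-enamide
Conditions: CDI, CH2Cl2, 0 °C to rt; then MeNHOMe·HCl, rt
Reagents that add atoms: N,O-dimethylhydroxylamine hydrochloride, CNOC.Cl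
Why: Activation of the acid as its acyl imidazolide followed by aminolysis is a standard Weinreb amide formation that does not affect the Z alkene.

Step 2
Reactants: 3 tert-butyl(dimethyl)(pent-4-yn-1-yloxy)silane; 2 (Z)-N-methoxy-N-methyloctadec-9-enamide
Product: 4 (14Z)-1-{[tert-butyl(dimethyl)silyl]oxy}tricos-14-en-4-yn-6-one
Conditions: 3 (1.2 equiv), n-BuLi, THF, −78 °C; then 2, −78 to 0 °C; sat. aq. NH4Cl
Reagents that add atoms: none
Why: The lithium acetylide adds once to the Weinreb amide because the chelated tetrahedral adduct survives until the quench (Weinreb ketone synthesis), giving the ynone that already holds C5, C6, C1 and the C2–C4 arm.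

Step 3
Reactants: 4 (14Z)-1-{[tert-butyl(dimethyl)silyl]oxy}tricos-14-en-4-yn-6-one
Product: 5 (Z)-1-[2-(3-{[tert-butyl(dimethyl)silyl]oxy}propyl)-1,3-dithian-2-yl]nonadec-10-en-2-one
Conditions: HS(CH2)3SH (1.1 equiv), NaOMe (1.2 equiv), MeOH/CH2Cl2 4:1, −10 °C to rt, argon, dark
Reagents that add atoms: propane-1,3-dithiol, SCCCS
Why: Base-mediated double conjugate (thia-Michael) addition of a 1,3-dithiol to an ynone is thermodynamically driven to the β-keto 1,3-dithiane, which masks C1 exactly β to the oleoyl ketone, while the ionic conditions leave the chain alkene and the silyl ether alone.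

Step 4
Reactants: 5 (Z)-1-[2-(3-{[tert-butyl(dimethyl)silyl]oxy}propyl)-1,3-dithian-2-yl]nonadec-10-en-2-one
Product: 6 (Z)-1-[2-(3-hydroxypropyl)-1,3-dithian-2-yl]nonadec-10-en-2-one
Conditions: HF·pyridine, pyridine, THF, 0 °C to rt
Reagents that add atoms: none
Why: Fluoride cleavage of a primary tert-butyldimethylsilyl ether (driven by Si–F bond formation) is selective and leaves the ketone, the dithiane and the Z alkene untouched.

Step 5
Reactants: 6 (Z)-1-[2-(3-hydroxypropyl)-1,3-dithian-2-yl]nonadec-10-en-2-one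
Product: 7 3-{2-[(10Z)-2-oxononadec-10-en-1-yl]-1,3-dithian-2-yl}propanal
Conditions: SO3·pyridine, DMSO, iPr2NEt, CH2Cl2, 0 °C
Reagents that add atoms: none
Why: Parikh–Doering oxidation (activated DMSO) should take the primary alcohol to the aldehyde without touching dithiane sulfur or the alkene, and its cold, non-acidic medium avoids aldol closure of the 1,6-keto aldehyde, which is used at once.

Step 6
Reactants: 7 3-{2-[(10Z)-2-oxononadec-10-en-1-yl]-1,3-dithian-2-yl}propanal
Product: 8 (8S)-8-[(Z)-heptadec-8-en-1-yl]-8-hydroxy-1,5-dithiaspiro[5.5]undecan-9-one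
Conditions: (5aS,10bR)-2-(pentafluorophenyl)-5a,10b-dihydro-4H,6H-indeno[2,1-b][1,2,4]triazolo[4,3-d][1,4]oxazin-2-ium tetrafluoroborate (10 mol %), Et3N (10 mol %), toluene (0.05 M), rt
Reagents that add atoms: none
Why: The carbene freed from the triazolium salt by the amine adds to the C4 aldehyde, proton transfer gives the Breslow enaminol, this acyl anion equivalent attacks the C5 ketone and the carbene is then expelled from the resulting alkoxide. This is the known carbene-catalysed enantioselective intramolecular crossed aldehyde–ketone benzoin reaction that turns keto aldehydes into cyclic tertiary α-ketols. The carbocycle (C4–C5–C6–C1–C2–C3) closes in the 6-exo-trig mode, the attacked C=O lying outside the new ring. The one new stereocentre, C5 (S), is set by the catalyst: its indane framework blocks one face of the enaminol while the ketone is held by a hydrogen bond from the enaminol hydroxyl to its oxygen, so that only one ketone face can reach C4 within the tether. The step needs chemoselectivity between the two carbonyls and over aldol closure through the C6 methylene, which the substrate secures because only the aldehyde has the C–H needed to form the enaminol and because a weak base at room temperature generates little enolate. The C1 dithiane helps as a gem-disubstituted centre that brings the two arms together and leaves no acidic or electrophilic site at C1, and the product, lacking a carbinol hydrogen, should not revert.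

Step 7
Reactants: 8 (8S)-8-[(Z)-heptadec-8-en-1-yl]-8-hydroxy-1,5-dithiaspiro[5.5]undecan-9-one
Product: 9 (8S)-8-[(Z)-heptadec-8-en-1-yl]-8-hydroxy-10-(phenylselanyl)-1,5-dithiaspiro[5.5]undecan-9-one (both C10 epimers)
Conditions: LiN(iPr)2 (2.2 equiv), THF, −78 °C; PhSeBr (1.1 equiv), −78 °C; sat. aq. NH4Cl at −78 °C
Reagents that add atoms: phenylselenenyl bromide, Br[Se]c1ccccc1
Why: After the hydroxyl is deprotonated the ketone can enolise only at C3 because C5 is fully substituted, and the lithium enolate is selenenylated on carbon at −78 °C (Reich α-selenenylation), the new C3 centre forming as an inconsequential mixture that the next step destroys.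

Step 8
Reactants: 9 (8S)-8-[(Z)-heptadec-8-en-1-yl]-8-hydroxy-10-(phenylselanyl)-1,5-dithiaspiro[5.5]undecan-9-one
Product: 11 (10S)-10-[(Z)-heptadec-8-en-1-yl]-10-hydroxy-1,5-dithiaspiro[5.5]undec-7-en-9-one, via phenylselenoxide 10 (not isolated)
Conditions: mCPBA (1.0 equiv), CH2Cl2, −78 °C; then iPr2NH (2 equiv), −78 °C to rt
Reagents that add atoms: none
Why: One equivalent of peracid at −78 °C should oxidise selenium much faster than thioacetal sulfur or the isolated alkene, and the α-keto selenoxide undergoes syn-elimination on warming (selenoxide elimination), necessarily toward C2 since C4 is the carbonyl, the amine suppressing acid-mediated side reactions and re-addition of PhSeOH.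

Step 9
Reactants: 11 (10S)-10-[(Z)-heptadec-8-en-1-yl]-10-hydroxy-1,5-dithiaspiro[5.5]undec-7-en-9-one
Product: 12 (8S,9S)-8-[(Z)-heptadec-8-en-1-yl]-1,5-dithiaspiro[5.5]undec-10-ene-8,9-diol
Conditions: Me4NBH(OAc)3 (5 equiv), MeCN/AcOH 1:1, −30 to 0 °C
Reagents that add atoms: none
Why: Ligand exchange puts the C5 hydroxyl on boron and hydride is then delivered intramolecularly to the C4 carbonyl from the face carrying that oxygen (Saksena–Evans hydroxyl-directed reduction), so hydrogen enters cis and the new C4 hydroxyl ends trans to the C5 hydroxyl, giving (4S) by 1,2-reduction because the reagent does not reduce undirected enones.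

Step 10
Reactants: 12 (8S,9S)-8-[(Z)-heptadec-8-en-1-yl]-1,5-dithiaspiro[5.5]undec-10-ene-8,9-diol
Product: 13 (4S,5S)-5-[(Z)-heptadec-8-en-1-yl]-4,5-dihydroxycyclohex-2-en-1-one (target)
Conditions: MeI (15 equiv), CaCO3 (5 equiv), MeCN/H2O 9:1, 40 °C, dark, sealed
Reagents that add atoms: water, O
Why: S-Methylation turns the allylic dithiane into a leaving group and water hydrolyses the resulting thionium ion to the C1 ketone (alkylative dithioacetal hydrolysis), which lands in conjugation with C2=C3, under carbonate-buffered near-neutral conditions that spare the Z alkene and avoid dehydration or retro-aldol of the β-hydroxy enone.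

Compound list
1 | oleic acid, (Z)-octadec-9-enoic acid | CCCCCCCC/C=C\CCCCCCCC(=O)O | starting material
2 | (Z)-N-methoxy-N-methyloctadec-9-enamide | CCCCCCCC/C=C\CCCCCCCC(=O)N(C)OC | intermediate
3 | tert-butyl(dimethyl)(pent-4-yn-1-yloxy)silane | C#CCCCO[Si](C)(C)C(C)(C)C | starting material
4 | (14Z)-1-{[tert-butyl(dimethyl)silyl]oxy}tricos-14-en-4-yn-6-one | CCCCCCCC/C=C\CCCCCCCC(=O)C#CCCCO[Si](C)(C)C(C)(C)C | intermediate
5 | (Z)-1-[2-(3-{[tert-butyl(dimethyl)silyl]oxy}propyl)-1,3-dithian-2-yl]nonadec-10-en-2-one | CCCCCCCC/C=C\CCCCCCCC(=O)CC1(CCCO[Si](C)(C)C(C)(C)C)SCCCS1 | intermediate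
6 | (Z)-1-[2-(3-hydroxypropyl)-1,3-dithian-2-yl]nonadec-10-en-2-one | CCCCCCCC/C=C\CCCCCCCC(=O)CC1(CCCO)SCCCS1 | intermediate
7 | 3-{2-[(10Z)-2-oxononadec-10-en-1-yl]-1,3-dithian-2-yl}propanal, the keto aldehyde for ring closure | CCCCCCCC/C=C\CCCCCCCC(=O)CC1(CCC=O)SCCCS1 | intermediate
8 | (8S)-8-[(Z)-heptadec-8-en-1-yl]-8-hydroxy-1,5-dithiaspiro[5.5]undecan-9-one | CCCCCCCC/C=C\CCCCCCC[C@]1(O)CC2(SCCCS2)CCC1=O | intermediate
9 | (8S)-8-[(Z)-heptadec-8-en-1-yl]-8-hydroxy-10-(phenylselanyl)-1,5-dithiaspiro[5.5]undecan-9-one, both C10 epimers | CCCCCCCC/C=C\CCCCCCC[C@]1(O)CC2(SCCCS2)CC([Se]c3ccccc3)C1=O | intermediate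
10 | (8S)-10-(benzeneseleninyl)-8-[(Z)-heptadec-8-en-1-yl]-8-hydroxy-1,5-dithiaspiro[5.5]undecan-9-one, not isolated | CCCCCCCC/C=C\CCCCCCC[C@]1(O)CC2(SCCCS2)CC([Se](=O)c3ccccc3)C1=O | intermediate
11 | (10S)-10-[(Z)-heptadec-8-en-1-yl]-10-hydroxy-1,5-dithiaspiro[5.5]undec-7-en-9-one | CCCCCCCC/C=C\CCCCCCC[C@]1(O)CC2(SCCCS2)C=CC1=O | intermediate
12 | (8S,9S)-8-[(Z)-heptadec-8-en-1-yl]-1,5-dithiaspiro[5.5]undec-10-ene-8,9-diol, trans-diol | CCCCCCCC/C=C\CCCCCCC[C@]1(O)CC2(SCCCS2)C=C[C@@H]1O | intermediate
13 | (4S,5S)-5-[(Z)-heptadec-8-en-1-yl]-4,5-dihydroxycyclohex-2-en-1-one | CCCCCCCC/C=C\CCCCCCC[C@]1(O)CC(=O)C=C[C@@H]1O | target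

Total step count: 10. Longest linear sequence: 10 steps (from oleic acid 1 to 13).

Steps most likely to fail

Step 6. Aldol closure through the C6 enolate, intermolecular acyloin formation, or weak discrimination between the faces of a ketone flanked by two methylene groups may compete. Fallback, from 7 back to 8: the same C4–C5 bond is made by ketyl coupling, without carbene or base. SmI2 (2.5 equiv) with t-BuOH in THF at −78 °C should close 7 to the racemic cis-diol rel-(8S,9R)-8-[(Z)-heptadec-8-en-1-yl]-1,5-dithiaspiro[5.5]undecane-8,9-diol F1 (pinacol cyclisation, cis through a samarium-bridged diketyl; both sulfur atoms sit too far from the ketyl carbons to be expelled). SO3·pyridine/DMSO/iPr2NEt then oxidises only the secondary carbinol to racemic 8-[(Z)-heptadec-8-en-1-yl]-8-hydroxy-1,5-dithiaspiro[5.5]undecan-9-one F2. Preparative chromatography on a chiral stationary phase (amylose tris(3,5-dimethylphenylcarbamate)) returns 8, at the cost of half the material.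

Step 8. Oxidation at a dithiane sulfur or at the chain alkene may compete with oxidation at selenium, and PhSeOH may add back to the olefin. Fallback, from 8 to 13 (replacing steps 7–10): the double bond is introduced only after sulfur has been removed.
- Me4NBH(OAc)3 in MeCN/AcOH reduces 8 by hydroxyl delivery to the saturated trans-diol (8S,9S)-8-[(Z)-heptadec-8-en-1-yl]-1,5-dithiaspiro[5.5]undecane-8,9-diol F3.
- TESOTf/2,6-lutidine gives (8S,9S)-8-[(Z)-heptadec-8-en-1-yl]-8,9-bis(triethylsilyloxy)-1,5-dithiaspiro[5.5]undecane F4.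
- MeI/CaCO3 in aqueous MeCN frees (3S,4S)-3-[(Z)-heptadec-8-en-1-yl]-3,4-bis(triethylsilyloxy)cyclohexan-1-one F5.
- LiN(iPr)2/Me3SiCl in THF at −78 °C should enolise toward C2, because the C6 methylene is neopentylic and next to the silyloxy-bearing C5, giving (4S,5S)-5-[(Z)-heptadec-8-en-1-yl]-4,5-bis(triethylsilyloxy)-1-(trimethylsilyloxy)cyclohex-1-ene F6.
- Pd(OAc)2 in MeCN (Saegusa–Ito dehydrogenation) gives (4S,5S)-5-[(Z)-heptadec-8-en-1-yl]-4,5-bis(triethylsilyloxy)cyclohex-2-en-1-one F7.
- HF·pyridine in THF/pyridine removes both silyl groups to give 13.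

Step 9. Ligand exchange at the hindered tertiary hydroxyl may be slow, leaving the conjugated carbonyl unreduced, or undirected hydride delivery may erode the trans relationship. Fallback, from 11 back to 12: stereocontrol is moved from the substrate to the reagent. 1-(Trimethylsilyl)imidazole caps the tertiary hydroxyl to give (10S)-10-[(Z)-heptadec-8-en-1-yl]-10-(trimethylsilyloxy)-1,5-dithiaspiro[5.5]undec-7-en-9-one F8. Corey–Bakshi–Shibata reduction with catecholborane and (3aR)-1-methyl-3,3-diphenyltetrahydro-1H,3H-pyrrolo[1,2-c][1,3,2]oxazaborole (20 mol %, toluene, −78 °C; antipode chosen with the fully substituted carbon as the large group, and catecholborane leaves the chain alkene alone at this temperature) should give (9S,10S)-10-[(Z)-heptadec-8-en-1-yl]-10-(trimethylsilyloxy)-1,5-dithiaspiro[5.5]undec-7-en-9-ol F9. Citric acid in MeOH at 0 °C removes the silyl group and returns 12.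

Further compounds
F1 | step 6 | rel-(8S,9R)-8-[(Z)-heptadec-8-en-1-yl]-1,5-dithiaspiro[5.5]undecane-8,9-diol (racemic cis-diol, one enantiomer drawn) | CCCCCCCC/C=C\CCCCCCC[C@]1(O)CC2(SCCCS2)CC[C@H]1O
F2 | step 6 | racemic 8-[(Z)-heptadec-8-en-1-yl]-8-hydroxy-1,5-dithiaspiro[5.5]undecan-9-one | CCCCCCCC/C=C\CCCCCCCC1(O)CC2(SCCCS2)CCC1=O
F3 | step 8 | (8S,9S)-8-[(Z)-heptadec-8-en-1-yl]-1,5-dithiaspiro[5.5]undecane-8,9-diol | CCCCCCCC/C=C\CCCCCCC[C@]1(O)CC2(SCCCS2)CC[C@@H]1O
F4 | step 8 | (8S,9S)-8-[(Z)-heptadec-8-en-1-yl]-8,9-bis(triethylsilyloxy)-1,5-dithiaspiro[5.5]undecane | CCCCCCCC/C=C\CCCCCCC[C@]1(O[Si](CC)(CC)CC)CC2(SCCCS2)CC[C@@H]1O[Si](CC)(CC)CC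
F5 | step 8 | (3S,4S)-3-[(Z)-heptadec-8-en-1-yl]-3,4-bis(triethylsilyloxy)cyclohexan-1-one | CCCCCCCC/C=C\CCCCCCC[C@]1(O[Si](CC)(CC)CC)CC(=O)CC[C@@H]1O[Si](CC)(CC)CC
F6 | step 8 | (4S,5S)-5-[(Z)-heptadec-8-en-1-yl]-4,5-bis(triethylsilyloxy)-1-(trimethylsilyloxy)cyclohex-1-ene | CCCCCCCC/C=C\CCCCCCC[C@]1(O[Si](CC)(CC)CC)CC(O[Si](C)(C)C)=CC[C@@H]1O[Si](CC)(CC)CC
F7 | step 8 | (4S,5S)-5-[(Z)-heptadec-8-en-1-yl]-4,5-bis(triethylsilyloxy)cyclohex-2-en-1-one | CCCCCCCC/C=C\CCCCCCC[C@]1(O[Si](CC)(CC)CC)CC(=O)C=C[C@@H]1O[Si](CC)(CC)CC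
F8 | step 9 | (10S)-10-[(Z)-heptadec-8-en-1-yl]-10-(trimethylsilyloxy)-1,5-dithiaspiro[5.5]undec-7-en-9-one | CCCCCCCC/C=C\CCCCCCC[C@]1(O[Si](C)(C)C)CC2(SCCCS2)C=CC1=O
F9 | step 9 | (9S,10S)-10-[(Z)-heptadec-8-en-1-yl]-10-(trimethylsilyloxy)-1,5-dithiaspiro[5.5]undec-7-en-9-ol | CCCCCCCC/C=C\CCCCCCC[C@]1(O[Si](C)(C)C)CC2(SCCCS2)C=C[C@@H]1O
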